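1. A percentage point of the charged starting material is the unit here. The enzyme and its forms together amount to 0.0016 mol% of the charge, so starting material left, any not yet dosed included, is 100 % minus target minus side product.

| flask | starting material | second substrate | enzyme | remark | time |
|---|---|---|---|---|---|
| Monday's | 20 mM | 1.8 equiv | 0.0016 mol% | run made earlier |  |
| Wednesday's | 20 mM | 1.2 equiv | 0.0016 mol% | run made earlier |  |
| Sunday's | 20 mM | 2.7 equiv | 0.0016 mol% | run made earlier |  |
| Thursday's | 20 mM | 1.8 equiv | 8.0 × 10⁻⁴ mol% | run made earlier |  |
| dusk | 20 mM (in portions, 5, over 15 h) | 1.80 equiv | 0.0016 mol% | first portion at the start, last at 15 h | 25 h |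
| autumn | 20 mM | 1.80 equiv | 0.0016 mol% | everything together at the start | 25 h |
| dawn | 20 mM | 1.80 equiv (fed, over 15 h) | 0.0016 mol% | all else is in the flask from the start; the feed brings no volume worth counting | 25 h |
| noon | 20 mM (fed, over 15 h) | 1.80 equiv | 0.0016 mol% | all else is in the flask from the start; the feed brings no volume worth counting | 25 h |

| run | time / h | side product / % | target / % |
|---|---|---|---|
| Monday's | 1.33 | 2 | 13 |
| Monday's | 2.00 | 8 | 18 |
| Monday's | 3.00 | 13 | 21 |
| Monday's | 4.00 | 21 | 23 |
| Monday's | 6.00 | 31 | 27 |
| Monday's | 10.0 | 45 | 22 |
| Monday's | 15.0 | 57 | 21 |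
| Wednesday's | 1.33 | 5 | 11 |
| Wednesday's | 4.00 | 13 | 19 |
| Wednesday's | 8.00 | 36 | 18 |
| Wednesday's | 10.0 | 38 | 16 |
| Wednesday's | 15.0 | 54 | 14 |
| Wednesday's | 20.0 | 61 | 7 |
| Wednesday's | 25.0 | 70 | 9 |
| Sunday's | 1.33 | 4 | 21 |
| Sunday's | 4.00 | 26 | 34 |
| Sunday's | 8.00 | 44 | 36 |
| Sunday's | 10.0 | 48 | 35 |
| Sunday's | 15.0 | 60 | 33 |
| Sunday's | 20.0 | 61 | 35 |
| Sunday's | 25.0 | 64 | 33 |
| Thursday's | 2.00 | 7 | 12 |
| Thursday's | 6.00 | 22 | 16 |
| Thursday's | 12.0 | 41 | 13 |
| Thursday's | 20.0 | 56 | 8 |
| Thursday's | 25.0 | 63 | 7 |

(scatter of a reading: 1.5 percentage points)

- percentages count the starting material that a species holds: one spent catalyst A or side product counts as two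
- reactions considered so far: ternary complex -> enzyme + target; starting complex -> spent catalyst B; target + starting complex -> spent catalyst A; starting material + target -> side product; starting material + enzyme <-> starting complex; second substrate + starting complex <-> ternary complex

- the flask that comes out highest in amount of side product, in percent of the starting material charged, or "all alike" when all lie within 1.5 percentage points (dusk / autumn / dawn / noon / all alike)
- side product at the end, in percent of the starting material charged, dusk
- side product at the end, in percent of the starting material charged, autumn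
- side product at the end, in percent of the starting material charged, dawn
- side product at the end, in percent of the starting material charged, noon

2. Side product forms from starting material and target, so its pace should follow their product. Call the pairing constant the fraction of the charge gained as side product per hour, divided by the starting-material fraction times the target fraction, both taken as means over the interval. Monday's run from 10.0 h to 15.0 h reads 0.406 h⁻¹. Thursday's run, with half the enzyme, reads 0.436 h⁻¹ from 12.0 h to 20.0 h. Within the scatter these agree, so the mean is kept: 0.421 h⁻¹.

3. At 6.00 h, Monday's run holds starting material 42.0 % and target 27 %, while Thursday's run holds 62.0 % and 16 %. The pairing constant therefore reckons the side pace at 0.0477 h⁻¹ for Monday's run and 0.0418 h⁻¹ for Thursday's run. At its last reading, 25.0 h, Thursday's run reads more starting material than Monday's run reads at 15.0 h, 30.0 % against 22.0 %, but less target, 7 % against 21 %. Its reckoned pace at that reading is thus 0.00884 h⁻¹, below the 0.0195 h⁻¹ of Monday's run at 15.0 h.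

4. Autumn repeats Monday's recipe. From 15.0 h, with starting material and target near their mean 21.5 % and falling together, and with further enzyme turnover left out, side product in autumn is reckoned to reach 70.4 %. This reckoning gives no figure for the dosed flasks.

5. The forecast names autumn as highest and gives 57 %, 69 %, 46 % and 55 % for dusk, autumn, dawn and noon, saying “Autumn simply extends Monday”; its autumn figure lies below the 70.4 % reckoned here.

6. The flasks give 60.1 %, 71.4 %, 55.8 % and 61.3 % in that order, so autumn stands highest.

    ternary complex → enzyme + target (k = 49000 h⁻¹)
    starting complex → spent catalyst B (k = 0.180 h⁻¹)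
    target + starting complex → spent catalyst A (k = 97.0 M⁻¹ h⁻¹)
    starting material + target → side product (k = 11.0 M⁻¹ h⁻¹)
    starting material + enzyme ⇌ starting complex (K = 49.0 M⁻¹, k = 11000 M⁻¹ s⁻¹)
    second substrate + starting complex ⇌ ternary complex (K = 13.0 M⁻¹, k = 20000 M⁻¹ s⁻¹)

Autumn ends with starting material 10.7 % and target 17.9 %, so the pairing constant gives a pace of 0.00803 h⁻¹. A neighbouring flask, the same as autumn but with 0.0027 mol% of enzyme, ends with starting material 2.50 % and target 33.7 %. The same reckoning gives it 0.00355 h⁻¹, less than autumn's pace. That neighbour ends with side product 63.8 %, below autumn's 71.4 %.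

The readings were generated by integration from invented constants.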